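**Plan**

1. Retrosynthesis: after removal of six benzyl ethers and return of the lower 4‑OH to a C4 sulfide, one cut undoes both the C4–C6′ interflavan bond and the upper pyran ring (C2 moved from C3 back to C4). This gives 2‑aryl‑2,3‑dihydrobenzofuran‑3‑carbaldehyde 20 and lower flavan 18.
2. Enabling feature: in the upper pyran ring C4 is benzylic, para to O7 and ortho to O1, C3 carries oxygen, and C2 carries O1 plus an electron‑rich aryl group. The ring is therefore the capture product of a 3‑oxy‑flavan‑4‑yl cation, which a 3‑formyl dihydrobenzofuran can reach by a 1,2‑shift of C2.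
3. The lower flavan is traced back by a 1,2‑aryl shift (phenonium ion) to the cis‑3‑hydroxymethyl form of the same dihydrobenzofuran (11). Compound 11 is cut at the furan C2–C3 bond (carbenoid C–H insertion) to an aryl diazoacetate made from gallacetophenone.
4. Forward order of rings: ring A (bought) → furan ring (step 6) → lower pyran ring by ring expansion (step 9) → upper pyran ring by ring expansion with formation of the interflavan bond (step 13) → lower 4‑OH → debenzylation.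
5. Stereochemistry: C2 of both units comes from the chiral rhodium catalyst (step 6); lower C3 from anti opening of the phenonium ion; upper C3 from the trans aldehyde through the rotamer of the shift; upper C4 and lower C4 from attack on 2,3‑cis flavan‑4‑yl cations anti to O3.

Key step: step 13

Assumption: Rh2(R‑PTTL)4 is taken to give the (2S,3R) cis ester 10; if its sense of induction is the opposite, the enantiomeric catalyst Rh2(S‑PTTL)4 is used instead.

**Step 1**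
Reactants: 1 1‑(2,3,4‑trihydroxyphenyl)ethan‑1‑one (gallacetophenone)
Product: 2 1‑[3,4‑bis(benzyloxy)‑2‑hydroxyphenyl]ethan‑1‑one
Conditions: BnBr (2.1 equiv), K2CO3, DMF, rt
Reagents that add atoms: benzyl bromide BrCc1ccccc1
Why: Williamson etherification in which the 2‑OH, hydrogen‑bonded to the acetyl carbonyl, is the least reactive phenol, so two equivalents of BnBr should alkylate O‑4 and O‑3 only.

**Step 2**
Reactants: 2 1‑[3,4‑bis(benzyloxy)‑2‑hydroxyphenyl]ethan‑1‑one; 3 1‑(benzyloxy)‑4‑(chloromethyl)benzene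
Product: 4 1‑[3,4‑bis(benzyloxy)‑2‑{[4‑(benzyloxy)phenyl]methoxy}phenyl]ethan‑1‑one
Conditions: K2CO3, KI (cat.), DMF, 70 °C
Reagents that add atoms: none
Why: Williamson etherification of the chelated 2‑OH under more forcing conditions attaches the benzylic ether whose CH2 becomes C2 of both flavan units, its aryl group being ring B.

**Step 3**
Reactants: 4 1‑[3,4‑bis(benzyloxy)‑2‑{[4‑(benzyloxy)phenyl]methoxy}phenyl]ethan‑1‑one
Product: 6 1‑[3,4‑bis(benzyloxy)‑2‑{[4‑(benzyloxy)phenyl]methoxy}phenyl]‑2‑diazoethan‑1‑one, via trifluoroacetyl diketone 5 (not isolated)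
Conditions: LiN(SiMe3)2 (LiHMDS), THF, −78 °C; CF3CO2CH2CF3; aq HCl; then MsN3, Et3N, H2O, MeCN, rt
Reagents that add atoms: methanesulfonyl azide CS(=O)(=O)N=[N+]=[N-]
Why: Detrifluoroacetylative diazo transfer (Regitz type), in which the lithium enolate is trifluoroacetylated to the activated 1,3‑diketone 5 and this takes up N2 from the sulfonyl azide with loss of the trifluoroacetyl group.

**Step 4**
Reactants: 6 1‑[3,4‑bis(benzyloxy)‑2‑{[4‑(benzyloxy)phenyl]methoxy}phenyl]‑2‑diazoethan‑1‑one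
Product: 8 methyl 2‑[3,4‑bis(benzyloxy)‑2‑{[4‑(benzyloxy)phenyl]methoxy}phenyl]acetate, via aryl ketene 7 (not isolated)
Conditions: PhCO2Ag (silver benzoate, 10 mol %), Et3N, MeOH/THF, rt
Reagents that add atoms: methanol CO
Why: Wolff rearrangement (second half of an Arndt–Eistert homologation), the 1,2‑aryl shift giving ketene 7 that methanol traps as the arylacetate under neutral conditions that spare the acid‑labile 4‑alkoxybenzyl ether.

**Step 5**
Reactants: 8 methyl 2‑[3,4‑bis(benzyloxy)‑2‑{[4‑(benzyloxy)phenyl]methoxy}phenyl]acetate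
Product: 9 methyl 2‑[3,4‑bis(benzyloxy)‑2‑{[4‑(benzyloxy)phenyl]methoxy}phenyl]‑2‑diazoacetate
Conditions: p‑ABSA, DBU, MeCN, 0 °C to rt
Reagents that add atoms: 4‑acetamidobenzenesulfonyl azide CC(=O)Nc1ccc(cc1)S(=O)(=O)N=[N+]=[N-]
Why: Regitz diazo transfer to the benzylic CH2 of an arylacetate is the standard entry to donor/acceptor aryl diazoacetates.

**Step 6**
Reactants: 9 methyl 2‑[3,4‑bis(benzyloxy)‑2‑{[4‑(benzyloxy)phenyl]methoxy}phenyl]‑2‑diazoacetate
Product: 10 methyl (2S,3R)‑6,7‑bis(benzyloxy)‑2‑[4‑(benzyloxy)phenyl]‑2,3‑dihydro‑1‑benzofuran‑3‑carboxylate (2,3‑cis)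
Conditions: Rh2(R‑PTTL)4 [dirhodium tetrakis(N‑phthaloyl‑(R)‑tert‑leucinate)] (1 mol %), toluene, −78 °C
Reagents that add atoms: none
Why: Intramolecular 1,5 C–H insertion of the rhodium donor/acceptor carbenoid into the ether‑activated benzylic CH2 (five‑membered ring closure) is the established enantioselective route to cis‑2‑aryl‑2,3‑dihydrobenzofuran‑3‑carboxylates, the chiral carboxylate ligands setting C2 and the concerted insertion the kinetic 2,3‑cis relation.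

**Step 7**
Reactants: 10 methyl (2S,3R)‑6,7‑bis(benzyloxy)‑2‑[4‑(benzyloxy)phenyl]‑2,3‑dihydro‑1‑benzofuran‑3‑carboxylate
Product: 11 [(2S,3S)‑6,7‑bis(benzyloxy)‑2‑[4‑(benzyloxy)phenyl]‑2,3‑dihydro‑1‑benzofuran‑3‑yl]methanol (2,3‑cis)
Conditions: LiAlH4, THF, 0 °C
Reagents that add atoms: none
Why: Hydride reduction of the ester to the primary alcohol, addition being faster than enolisation at 0 °C so that the cis relation should be kept.

**Step 8**
Reactants: 11 [(2S,3S)‑6,7‑bis(benzyloxy)‑2‑[4‑(benzyloxy)phenyl]‑2,3‑dihydro‑1‑benzofuran‑3‑yl]methanol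
Product: 12 [(2S,3S)‑6,7‑bis(benzyloxy)‑2‑[4‑(benzyloxy)phenyl]‑2,3‑dihydro‑1‑benzofuran‑3‑yl]methyl methanesulfonate
Conditions: MsCl, Et3N, CH2Cl2, −20 °C
Reagents that add atoms: methanesulfonyl chloride CS(Cl)(=O)=O
Why: Sulfonylation of a primary alcohol, run cold and taken on at once because the neighbouring electron‑rich aryl group already assists ionisation.

**Step 9**
Reactants: 12 [(2S,3S)‑6,7‑bis(benzyloxy)‑2‑[4‑(benzyloxy)phenyl]‑2,3‑dihydro‑1‑benzofuran‑3‑yl]methyl methanesulfonate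
Product: 14 (2R,3R)‑7,8‑bis(benzyloxy)‑2‑[4‑(benzyloxy)phenyl]‑3,4‑dihydro‑2H‑1‑benzopyran‑3‑ol (4′,7,8‑tri‑O‑benzyl‑epioritin), via phenonium ion 13 (not isolated)
Conditions: (CF3)2CHOH/H2O (4:1), 2,6‑lutidine, 40 °C
Reagents that add atoms: water O
Why: Solvolysis with neighbouring aryl participation (Ar1‑3, phenonium ion; Wagner–Meerwein 1,2‑aryl shift as in the solvolysis of 2‑arylalkyl sulfonates and the fluorenylmethyl to phenanthrene ring expansion), in which the ring carbon para to OBn and ortho to the ring oxygen displaces mesylate and water opens the cyclopropane of 13 at its secondary carbon anti to the departing aryl bond, so that the furan becomes the pyran ring and the cis C2‑aryl/C3‑CH2 relation becomes the 2,3‑cis (2R,3R) flavan‑3‑ol.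

**Step 10**
Reactants: 14 (2R,3R)‑7,8‑bis(benzyloxy)‑2‑[4‑(benzyloxy)phenyl]‑3,4‑dihydro‑2H‑1‑benzopyran‑3‑ol
Product: 16 (2R,3R,4S)‑7,8‑bis(benzyloxy)‑2‑[4‑(benzyloxy)phenyl]‑4‑(2‑ethoxyethoxy)‑3,4‑dihydro‑2H‑1‑benzopyran‑3‑ol, via flavan‑4‑yl hydroquinonate ion pair 15 (not isolated)
Conditions: DDQ, EtOCH2CH2OH, CH2Cl2, rt
Reagents that add atoms: 2‑ethoxyethanol CCOCCO
Why: DDQ benzylic oxidation (hydride abstraction at C4, para to the 7‑alkoxy group, gives ion pair 15) followed by capture of the cation by the alcohol trans to the axial 3‑OH should give the 4β ether, as is known for benzylated epi‑flavan‑3‑ols.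

**Step 11**
Reactants: 16 (2R,3R,4S)‑7,8‑bis(benzyloxy)‑2‑[4‑(benzyloxy)phenyl]‑4‑(2‑ethoxyethoxy)‑3,4‑dihydro‑2H‑1‑benzopyran‑3‑ol
Product: 18 (2R,3S,4S)‑4‑(benzylsulfanyl)‑7,8‑bis(benzyloxy)‑2‑[4‑(benzyloxy)phenyl]‑3,4‑dihydro‑2H‑1‑benzopyran‑3‑ol, via flavan‑4‑yl alkoxytrifluoroborate ion pair 17 (not isolated)
Conditions: BnSH, BF3·OEt2 (0.2 equiv), CH2Cl2, −78 to −20 °C
Reagents that add atoms: phenylmethanethiol SCc1ccccc1
Why: Lewis‑acid‑catalysed exchange of the C4 alkoxy group for sulfur (SN1: BF3 binds the ether oxygen, ionisation gives ion pair 17, the thiol enters trans to the 3‑OH and the borate returns BF3 and 2‑ethoxyethanol) gives a C4 sulfide that hard Lewis acids do not ionise, which masks the future 4‑OH during the coupling.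

**Step 12**
Reactants: 11 [(2S,3S)‑6,7‑bis(benzyloxy)‑2‑[4‑(benzyloxy)phenyl]‑2,3‑dihydro‑1‑benzofuran‑3‑yl]methanol
Product: 20 (2S,3S)‑6,7‑bis(benzyloxy)‑2‑[4‑(benzyloxy)phenyl]‑2,3‑dihydro‑1‑benzofuran‑3‑carbaldehyde (2,3‑trans), via cis aldehyde 19 (not isolated)
Conditions: Dess–Martin periodinane, CH2Cl2, rt; aq NaHCO3 wash; then DBU (0.1 equiv), CH2Cl2, rt
Reagents that add atoms: none
Why: Dess–Martin oxidation to cis aldehyde 19 and base‑catalysed epimerisation through the enol to the more stable 2,3‑trans aldehyde, C2 staying untouched because ring opening by retro‑oxa‑Michael would be a disfavoured 5‑endo process.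

**Step 13**
Reactants: 20 (2S,3S)‑6,7‑bis(benzyloxy)‑2‑[4‑(benzyloxy)phenyl]‑2,3‑dihydro‑1‑benzofuran‑3‑carbaldehyde; 18 (2R,3S,4S)‑4‑(benzylsulfanyl)‑7,8‑bis(benzyloxy)‑2‑[4‑(benzyloxy)phenyl]‑3,4‑dihydro‑2H‑1‑benzopyran‑3‑ol
Product: 24 hexa‑O‑benzyl epioritin‑(4β→6)‑epioritin carrying a 4β‑benzylsulfanyl group on the lower unit (full name in the list), via silyl oxocarbenium ion 21 (not isolated), via silyloxy flavan‑4‑yl cation 22 (not isolated), via 3‑O‑silyl ether 23 (not isolated)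
Conditions: Me3SiOTf (TMSOTf, 0.2 equiv), 4 Å MS, CH2Cl2, −78 to −40 °C, 18 in excess (3 equiv); aq NaHCO3
Reagents that add atoms: none
Why: Proposed new method: TMSOTf silylates the formyl oxygen of 20 to oxocarbenium ion 21, and the C2–C3 bond of the dihydrobenzofuran, the best σ‑donor on the α‑carbon because C2 carries the ring oxygen and the 4‑benzyloxyphenyl group, shifts to the formyl carbon with retention at C2; the closest known reaction types are the acid‑catalysed aldehyde–ketone rearrangement (1,2‑shift to a protonated formyl group) and, read backwards, the Meinwald ring contraction of flav‑3‑ene oxides, and what is new is the interception of the rearranged cation by an arene. The shift is the ring‑forming event: the five‑membered ring becomes the pyran ring by a one‑carbon ring expansion (the formyl carbon is inserted between C2 and the benzylic carbon and becomes C3), leaving benzylic cation 22 at C4, stabilised by O7 (para) and O1 (ortho), which is the cation of Lewis‑acid interflavan couplings. C3 is set in the shift by the rotamer of 21: the C=O+ bond must stand perpendicular to the migrating bond, and the rotamer that turns the bulky O–Si group away from the fused benzene ring (formyl H over the ring) places oxygen cis to the C2 aryl group when the formyl group of 20 is trans to it, which is why the trans aldehyde is used. C4 is set by Friedel–Crafts attack of C6 of 18 (ortho to O7, para to O1, the most nucleophilic arene position present) on the face of 22 anti to both the 3‑silyloxy and the 2‑aryl group, the usual 3,4‑trans (4β) course of 2,3‑cis flavan‑4‑yl cations. The step needs the shift to outrun direct arene addition to 21, a 1,2‑hydride shift with aromatisation to the benzofuran, and heterolysis of C2–C3 (loss of configuration at C2); the strong cation stabilisation at C4, the α‑oxygen on the migrating carbon, the low temperature, the excess of 18 and its inert C4 sulfide are what should secure it, and silyl ether 23 is cleaved in the flask by the triflic acid released, which returns the catalyst.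

**Step 14**
Reactants: 24 hexa‑O‑benzyl epioritin‑(4β→6)‑epioritin carrying a 4β‑benzylsulfanyl group on the lower unit
Product: 26 hexa‑O‑benzyl epioritin‑(4β→6)‑epioritin‑4β‑ol (full name in the list), via dimer C4 cation 25 (not isolated)
Conditions: AgOTf (silver triflate, CF3SO3Ag, 1.5 equiv), 2,6‑lutidine, THF/H2O (9:1), 0 °C, dilute
Reagents that add atoms: water O
Why: Silver‑assisted heterolysis of the benzylic C–S bond (thiophilic activation, SN1) gives cation 25, which water should capture trans to the axial 3‑OH to give the 4β (4S) alcohol, dilution and the large excess of water suppressing C‑alkylation.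

**Step 15**
Reactants: 26 hexa‑O‑benzyl epioritin‑(4β→6)‑epioritin‑4β‑ol
Product: 27 epioritin‑(4β→6)‑epioritin‑4β‑ol (target)
Conditions: H2 (1 atm), Pd(OH)2/C, THF/MeOH, rt, stopped at full debenzylation
Reagents that add atoms: none
Why: Hydrogenolysis of the six aryl benzyl ethers in a neutral medium, which should be faster than the acid‑promoted hydrogenolysis of the benzylic C4–OH, the ring C–O bonds and the interflavan bond being left intact as in procyanidin syntheses.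

**Compound list**

1 | 1‑(2,3,4‑trihydroxyphenyl)ethan‑1‑one (gallacetophenone) | CC(=O)c1ccc(O)c(O)c1O | starting material
2 | 1‑[3,4‑bis(benzyloxy)‑2‑hydroxyphenyl]ethan‑1‑one | CC(=O)c1ccc(OCc2ccccc2)c(OCc2ccccc2)c1O | intermediate
3 | 1‑(benzyloxy)‑4‑(chloromethyl)benzene (4‑benzyloxybenzyl chloride) | ClCc1ccc(OCc2ccccc2)cc1 | starting material
4 | 1‑[3,4‑bis(benzyloxy)‑2‑{[4‑(benzyloxy)phenyl]methoxy}phenyl]ethan‑1‑one | CC(=O)c1ccc(OCc2ccccc2)c(OCc2ccccc2)c1OCc1ccc(OCc2ccccc2)cc1 | intermediate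
5 | 1‑[3,4‑bis(benzyloxy)‑2‑{[4‑(benzyloxy)phenyl]methoxy}phenyl]‑4,4,4‑trifluorobutane‑1,3‑dione (formed in the flask) | O=C(CC(=O)C(F)(F)F)c1ccc(OCc2ccccc2)c(OCc2ccccc2)c1OCc1ccc(OCc2ccccc2)cc1 | intermediate
6 | 1‑[3,4‑bis(benzyloxy)‑2‑{[4‑(benzyloxy)phenyl]methoxy}phenyl]‑2‑diazoethan‑1‑one | [N-]=[N+]=CC(=O)c1ccc(OCc2ccccc2)c(OCc2ccccc2)c1OCc1ccc(OCc2ccccc2)cc1 | intermediate
7 | 2‑[3,4‑bis(benzyloxy)‑2‑{[4‑(benzyloxy)phenyl]methoxy}phenyl]ethen‑1‑one (aryl ketene, formed in the flask) | O=C=Cc1ccc(OCc2ccccc2)c(OCc2ccccc2)c1OCc1ccc(OCc2ccccc2)cc1 | intermediate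
8 | methyl 2‑[3,4‑bis(benzyloxy)‑2‑{[4‑(benzyloxy)phenyl]methoxy}phenyl]acetate | COC(=O)Cc1ccc(OCc2ccccc2)c(OCc2ccccc2)c1OCc1ccc(OCc2ccccc2)cc1 | intermediate
9 | methyl 2‑[3,4‑bis(benzyloxy)‑2‑{[4‑(benzyloxy)phenyl]methoxy}phenyl]‑2‑diazoacetate | COC(=O)C(=[N+]=[N-])c1ccc(OCc2ccccc2)c(OCc2ccccc2)c1OCc1ccc(OCc2ccccc2)cc1 | intermediate
10 | methyl (2S,3R)‑6,7‑bis(benzyloxy)‑2‑[4‑(benzyloxy)phenyl]‑2,3‑dihydro‑1‑benzofuran‑3‑carboxylate (2,3‑cis) | COC(=O)[C@@H]1c2ccc(OCc3ccccc3)c(OCc3ccccc3)c2O[C@@H]1c1ccc(OCc2ccccc2)cc1 | intermediate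
11 | [(2S,3S)‑6,7‑bis(benzyloxy)‑2‑[4‑(benzyloxy)phenyl]‑2,3‑dihydro‑1‑benzofuran‑3‑yl]methanol (2,3‑cis) | OC[C@@H]1c2ccc(OCc3ccccc3)c(OCc3ccccc3)c2O[C@@H]1c1ccc(OCc2ccccc2)cc1 | intermediate
12 | [(2S,3S)‑6,7‑bis(benzyloxy)‑2‑[4‑(benzyloxy)phenyl]‑2,3‑dihydro‑1‑benzofuran‑3‑yl]methyl methanesulfonate (2,3‑cis) | CS(=O)(=O)OC[C@@H]1c2ccc(OCc3ccccc3)c(OCc3ccccc3)c2O[C@@H]1c1ccc(OCc2ccccc2)cc1 | intermediate
13 | phenonium ion from 12: cyclopropane‑fused arenium ion in which the former C3a is bonded both to C3 and to the former CH2OMs carbon (mesylate salt, formed in the flask) | C1[C@H]2[C@@H](c3ccc(OCc4ccccc4)cc3)[O+]=C3C(OCc4ccccc4)=C(OCc4ccccc4)C=C[C@]123.CS(=O)(=O)[O-] | intermediate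
14 | (2R,3R)‑7,8‑bis(benzyloxy)‑2‑[4‑(benzyloxy)phenyl]‑3,4‑dihydro‑2H‑1‑benzopyran‑3‑ol (4′,7,8‑tri‑O‑benzyl‑epioritin, 2,3‑cis) | O[C@@H]1Cc2ccc(OCc3ccccc3)c(OCc3ccccc3)c2O[C@@H]1c1ccc(OCc2ccccc2)cc1 | intermediate
15 | (2R,3R)‑7,8‑bis(benzyloxy)‑2‑[4‑(benzyloxy)phenyl]‑3‑hydroxy‑3,4‑dihydro‑2H‑1‑benzopyran‑4‑ylium 2,3‑dichloro‑5,6‑dicyano‑4‑hydroxyphenolate (flavan‑4‑yl cation paired with reduced DDQ, formed in the flask) | O[C@@H]1[CH+]c2ccc(OCc3ccccc3)c(OCc3ccccc3)c2O[C@@H]1c1ccc(OCc2ccccc2)cc1.[O-]c1c(Cl)c(Cl)c(O)c(C#N)c1C#N | intermediate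
16 | (2R,3R,4S)‑7,8‑bis(benzyloxy)‑2‑[4‑(benzyloxy)phenyl]‑4‑(2‑ethoxyethoxy)‑3,4‑dihydro‑2H‑1‑benzopyran‑3‑ol (2,3‑cis‑3,4‑trans) | O[C@@H]1[C@@H](OCCOCC)c2ccc(OCc3ccccc3)c(OCc3ccccc3)c2O[C@@H]1c1ccc(OCc2ccccc2)cc1 | intermediate
17 | (2R,3R)‑7,8‑bis(benzyloxy)‑2‑[4‑(benzyloxy)phenyl]‑3‑hydroxy‑3,4‑dihydro‑2H‑1‑benzopyran‑4‑ylium trifluoro(2‑ethoxyethoxy)borate (flavan‑4‑yl cation paired with the borate from 16 and BF3, formed in the flask) | O[C@@H]1[CH+]c2ccc(OCc3ccccc3)c(OCc3ccccc3)c2O[C@@H]1c1ccc(OCc2ccccc2)cc1.CCOCCO[B-](F)(F)F | intermediate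
18 | (2R,3S,4S)‑4‑(benzylsulfanyl)‑7,8‑bis(benzyloxy)‑2‑[4‑(benzyloxy)phenyl]‑3,4‑dihydro‑2H‑1‑benzopyran‑3‑ol (2,3‑cis‑3,4‑trans) | O[C@@H]1[C@@H](SCc2ccccc2)c2ccc(OCc3ccccc3)c(OCc3ccccc3)c2O[C@@H]1c1ccc(OCc2ccccc2)cc1 | intermediate
19 | (2S,3R)‑6,7‑bis(benzyloxy)‑2‑[4‑(benzyloxy)phenyl]‑2,3‑dihydro‑1‑benzofuran‑3‑carbaldehyde (2,3‑cis, formed in the flask) | O=C[C@@H]1c2ccc(OCc3ccccc3)c(OCc3ccccc3)c2O[C@@H]1c1ccc(OCc2ccccc2)cc1 | intermediate
20 | (2S,3S)‑6,7‑bis(benzyloxy)‑2‑[4‑(benzyloxy)phenyl]‑2,3‑dihydro‑1‑benzofuran‑3‑carbaldehyde (2,3‑trans) | O=C[C@H]1c2ccc(OCc3ccccc3)c(OCc3ccccc3)c2O[C@@H]1c1ccc(OCc2ccccc2)cc1 | intermediate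
21 | O‑trimethylsilyl oxocarbenium triflate of 20 (formed in the flask) | C[Si](C)(C)[O+]=C[C@H]1c2ccc(OCc3ccccc3)c(OCc3ccccc3)c2O[C@@H]1c1ccc(OCc2ccccc2)cc1.[O-]S(=O)(=O)C(F)(F)F | intermediate
22 | (2R,3R)‑7,8‑bis(benzyloxy)‑2‑[4‑(benzyloxy)phenyl]‑3‑[(trimethylsilyl)oxy]‑3,4‑dihydro‑2H‑1‑benzopyran‑4‑ylium triflate (2,3‑cis, formed in the flask) | C[Si](C)(C)O[C@@H]1[CH+]c2ccc(OCc3ccccc3)c(OCc3ccccc3)c2O[C@@H]1c1ccc(OCc2ccccc2)cc1.[O-]S(=O)(=O)C(F)(F)F | intermediate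
23 | 3‑O‑trimethylsilyl ether of 24 (silyl on the upper‑unit 3‑OH, formed in the flask) | C[Si](C)(C)O[C@@H]1[C@@H](c2cc3c(c(OCc4ccccc4)c2OCc2ccccc2)O[C@H](c2ccc(OCc4ccccc4)cc2)[C@H](O)[C@H]3SCc2ccccc2)c2ccc(OCc3ccccc3)c(OCc3ccccc3)c2O[C@@H]1c1ccc(OCc2ccccc2)cc1 | intermediate
24 | (2R,3S,4S)‑4‑(benzylsulfanyl)‑6‑[(2R,3R,4R)‑7,8‑bis(benzyloxy)‑2‑[4‑(benzyloxy)phenyl]‑3‑hydroxy‑3,4‑dihydro‑2H‑1‑benzopyran‑4‑yl]‑7,8‑bis(benzyloxy)‑2‑[4‑(benzyloxy)phenyl]‑3,4‑dihydro‑2H‑1‑benzopyran‑3‑ol (upper unit 2,3‑cis‑3,4‑trans, 4β‑aryl; the CIP label of upper C4 is R while O7′ is benzylated and S in the free phenol, with no change of geometry) | O[C@@H]1[C@@H](c2cc3c(c(OCc4ccccc4)c2OCc2ccccc2)O[C@H](c2ccc(OCc4ccccc4)cc2)[C@H](O)[C@H]3SCc2ccccc2)c2ccc(OCc3ccccc3)c(OCc3ccccc3)c2O[C@@H]1c1ccc(OCc2ccccc2)cc1 | intermediate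
25 | lower‑unit C4 cation of the dimer (24 without its benzylsulfanyl group; triflate salt, formed in the flask) | O[C@@H]1[C@@H](c2cc3c(c(OCc4ccccc4)c2OCc2ccccc2)O[C@H](c2ccc(OCc4ccccc4)cc2)[C@H](O)[CH+]3)c2ccc(OCc3ccccc3)c(OCc3ccccc3)c2O[C@@H]1c1ccc(OCc2ccccc2)cc1.[O-]S(=O)(=O)C(F)(F)F | intermediate
26 | (2R,3R,4S)‑6‑[(2R,3R,4R)‑7,8‑bis(benzyloxy)‑2‑[4‑(benzyloxy)phenyl]‑3‑hydroxy‑3,4‑dihydro‑2H‑1‑benzopyran‑4‑yl]‑7,8‑bis(benzyloxy)‑2‑[4‑(benzyloxy)phenyl]‑3,4‑dihydro‑2H‑1‑benzopyran‑3,4‑diol (hexa‑O‑benzyl ether of the target) | O[C@@H]1[C@@H](c2cc3c(c(OCc4ccccc4)c2OCc2ccccc2)O[C@H](c2ccc(OCc4ccccc4)cc2)[C@H](O)[C@H]3O)c2ccc(OCc3ccccc3)c(OCc3ccccc3)c2O[C@@H]1c1ccc(OCc2ccccc2)cc1 | intermediate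
27 | (2R,3R,4S)‑2‑(4‑hydroxyphenyl)‑6‑[(2R,3R,4S)‑3,7,8‑trihydroxy‑2‑(4‑hydroxyphenyl)‑3,4‑dihydro‑2H‑1‑benzopyran‑4‑yl]‑3,4‑dihydro‑2H‑1‑benzopyran‑3,4,7,8‑tetrol (epioritin‑(4β→6)‑epioritin‑4β‑ol) | Oc1ccc([C@H]2Oc3c(ccc(O)c3O)[C@H](c3cc4c(c(O)c3O)O[C@H](c3ccc(O)cc3)[C@H](O)[C@H]4O)[C@H]2O)cc1 | target

**Count and risks**

Total steps: 15. Longest linear sequence: 14 steps (steps 1 to 11, then 13 to 15); the aldehyde branch (steps 1 to 7, 12) joins at step 13.

Steps most likely to fail: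

Step 13 (Proposed new method). What may go wrong: direct Friedel–Crafts addition of 18 to the activated formyl group before the shift; a 1,2‑hydride shift followed by aromatisation to the 2‑arylbenzofuran; heterolysis of the C2–C3 bond with loss of configuration at C2; or poor rotamer control at C3. Fallback (sets out from 16 and 18, returns at 24; known chemistry, no new compound): 16 (1 equiv) and 18 (3 equiv) are combined with BF3·OEt2 in CH2Cl2 at −78 °C. The hard Lewis acid ionises the C4 ether of 16 to the flavan‑4‑yl cation but leaves the C4 sulfide of 18 alone (orthogonal activation), and C6 of 18 should attack trans to the 3‑OH to give 24 directly. The upper pyran ring then comes from step 9 and not from the ring expansion of 20.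

Step 9. What may go wrong: opening of the phenonium ion at its primary carbon (return to unrearranged alcohol 11), or proton loss from the bridged ion in place of attack at the secondary carbon. Fallback (sets out from 2, returns at 14; classical chalcone route, known chemistry): 2 is protected with MOMCl and NaH in DMF as 1‑[3,4‑bis(benzyloxy)‑2‑(methoxymethoxy)phenyl]ethan‑1‑one F1. Claisen–Schmidt condensation of this ketone with 4‑(benzyloxy)benzaldehyde (O=Cc1ccc(OCc2ccccc2)cc1; KOH, EtOH/THF) should give the (E)‑chalcone F2. Juliá–Colonna epoxidation (poly‑L‑leucine, urea–H2O2, DBU, THF) should give the (2R,3S)‑epoxy ketone F3. HCl in MeOH/THF removes the MOM group, and the freed phenol opens the epoxide at the benzylic carbon with inversion to give the (2R,3R)‑trans‑dihydroflavonol F4. LiAlH4/AlCl3 in Et2O/THF reduces the C4 carbonyl to CH2 and should give the (2R,3S)‑trans‑flavan‑3‑ol F5. Dess–Martin oxidation gives the (2R)‑flavan‑3‑one F6, and LiBH(s‑Bu)3 (L‑Selectride) in THF at −78 °C delivers hydride anti to the 2‑aryl group to give 14.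

Step 15. What may go wrong: over‑reduction, that is hydrogenolysis of the benzylic C4–OH of the lower unit once the para 7‑OH has been set free. Fallback (sets out from 26, returns at 27; known chemistry): the three alcohols of 26 are silylated with Et3SiOTf and 2,6‑lutidine in CH2Cl2 to give the tris(triethylsilyl) ether F7, whose benzylic C4–O bond is shielded. Hydrogenolysis (H2, Pd/C, EtOAc) removes the six benzyl groups and should give the hexaphenol tris(triethylsilyl) ether F8. HF·pyridine in THF at 0 °C then removes the silyl groups and gives 27.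

**Further compounds**

F0 | step 13 | none | none
F1 | step 9 | 1‑[3,4‑bis(benzyloxy)‑2‑(methoxymethoxy)phenyl]ethan‑1‑one | CC(=O)c1ccc(OCc2ccccc2)c(OCc2ccccc2)c1OCOC
F2 | step 9 | (E)‑1‑[3,4‑bis(benzyloxy)‑2‑(methoxymethoxy)phenyl]‑3‑[4‑(benzyloxy)phenyl]prop‑2‑en‑1‑one | O=C(/C=C/c1ccc(OCc2ccccc2)cc1)c1ccc(OCc2ccccc2)c(OCc2ccccc2)c1OCOC
F3 | step 9 | [3,4‑bis(benzyloxy)‑2‑(methoxymethoxy)phenyl][(2R,3S)‑3‑[4‑(benzyloxy)phenyl]oxiran‑2‑yl]methanone | O=C(c1ccc(OCc2ccccc2)c(OCc2ccccc2)c1OCOC)[C@@H]1O[C@H]1c1ccc(OCc2ccccc2)cc1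
F4 | step 9 | (2R,3R)‑7,8‑bis(benzyloxy)‑2‑[4‑(benzyloxy)phenyl]‑3‑hydroxy‑2,3‑dihydro‑4H‑1‑benzopyran‑4‑one (2,3‑trans) | O[C@H]1C(=O)c2ccc(OCc3ccccc3)c(OCc3ccccc3)c2O[C@@H]1c1ccc(OCc2ccccc2)cc1
F5 | step 9 | (2R,3S)‑7,8‑bis(benzyloxy)‑2‑[4‑(benzyloxy)phenyl]‑3,4‑dihydro‑2H‑1‑benzopyran‑3‑ol (2,3‑trans) | O[C@H]1Cc2ccc(OCc3ccccc3)c(OCc3ccccc3)c2O[C@@H]1c1ccc(OCc2ccccc2)cc1
F6 | step 9 | (2R)‑7,8‑bis(benzyloxy)‑2‑[4‑(benzyloxy)phenyl]‑2H‑1‑benzopyran‑3(4H)‑one | O=C1Cc2ccc(OCc3ccccc3)c(OCc3ccccc3)c2O[C@@H]1c1ccc(OCc2ccccc2)cc1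
F7 | step 15 | tris‑O‑(triethylsilyl) ether of 26 (upper 3‑O, lower 3‑O and lower 4‑O) | CC[Si](CC)(CC)O[C@@H]1[C@@H](c2cc3c(c(OCc4ccccc4)c2OCc2ccccc2)O[C@H](c2ccc(OCc4ccccc4)cc2)[C@H](O[Si](CC)(CC)CC)[C@H]3O[Si](CC)(CC)CC)c2ccc(OCc3ccccc3)c(OCc3ccccc3)c2O[C@@H]1c1ccc(OCc2ccccc2)cc1
F8 | step 15 | tris‑O‑(triethylsilyl) ether of 27 (upper 3‑O, lower 3‑O and lower 4‑O; all phenols free) | CC[Si](CC)(CC)O[C@@H]1[C@@H](c2cc3c(c(O)c2O)O[C@H](c2ccc(O)cc2)[C@H](O[Si](CC)(CC)CC)[C@H]3O[Si](CC)(CC)CC)c2ccc(O)c(O)c2O[C@@H]1c1ccc(O)cc1
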